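## Analysis of the target

The target 21 is an isoflavan, (3S)-3-(3-hydroxy-2,4,5-trimethoxyphenyl)-8-methoxychroman-7-ol. Benzene ring A is fused to a saturated pyran ring C (O1, C2, C3, C4, C4a, C8a), and a second benzene ring B sits on C3. Ring A has a free phenol at C7 beside a methoxy group at C8, and ring B has methoxy groups at C2', C4' and C5' and a free phenol at C3', so only C6' is unsubstituted. C3 is the only stereocentre; it carries hydrogen, ring B and the two ring methylenes C2 and C4, has no neighbouring stereocentre to relay from, and must be set by a chiral reagent or catalyst. In the target C3 is configurationally robust, but it is at risk in any intermediate where it lies α to a carbonyl group or next to a cationic carbon. Both rings are very electron-rich, so they are easily oxidised and easily alkylated by carbocations, and the methyl ethers flanked by two oxygens are the ones most exposed to Lewis acids. The main difficulty is ring B, where four contiguous oxygens must be installed and the inner one at C3' must end up different from its neighbours. The strategy treats C2', C3', C4' and C5' as the four carbons of a squaric ester, which arrive oxygenated and pairwise distinguishable, and C1' and C6' as the two carbons of an alkyne attached to C3 of a finished chroman.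

## Retrosynthetic reasoning

**21 from 20.** The two phenols are unmasked last. The O–benzyl bond at C7 and the O–isopropyl bond at C3' are cut. Both ether types fall to one Lewis-acid treatment that leaves aryl methyl ethers intact, so tetra-ether 20 already holds the whole skeleton and the stereocentre.

**20 from 18.** The methyl groups on the C2' and C5' oxygens are removed. These oxygens are para to each other, so demethylation and removal of two hydrogens leads back to quinone 18 by way of hydroquinone 19. The gain is that the C2' and C5' oxygens are distinguished from those at C3' and C4' by oxidation level rather than by protecting groups. The forward reaction is a one-pot reduction and double O-methylation.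

**18 from 16.** This is the key disconnection. The C1'–C2' bond is cut and ring B contracts to the 4-alkynyl-4-hydroxycyclobutenone 16. In 16 the ring carbonyl is the later C2', the carbinol carbon is C5', the two alkoxy-bearing carbons are C3' and C4', and the alkyne carbons are C6' and C1'. The cut is made here because it leaves every oxygen of ring B on the four-membered ring and every atom of rings A and C on the other side of the alkyne. No stereocentre is formed and C3 is a spectator. The forward reaction is a thermal ring expansion through ketene 17 and must close a six-membered, not a five-membered, ring.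

**16 from 11 and 14.** The carbinol–alkyne bond (C5'–C6') is cut, giving acetylide 15 from alkyne 11 and the mixed squarate 14. Squarate 14 carries the methyl/isopropyl distinction that becomes the C4' methoxy and the C3' phenol. The addition must take place at the carbonyl next to the methoxy-bearing carbon. The two carbonyls of 14 are nearly alike, so an isomer from attack at the other carbonyl must be removed. That cost is accepted because the step is convergent and fixes the oxygen pattern before ring B exists.

**14 from 12.** The mixed ester is traced to diisopropyl squarate 12 through monoester 13. Mono-hydrolysis followed by O-methylation avoids a statistical ester exchange.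

**11 from 8.** The alkyne carbon bonded to C3 is the former carboxyl carbon; the terminal carbon is added by one-carbon homologation of aldehyde 10. Aldehyde 10 comes from acid 8 by way of alcohol 9. C3 is α to a carbonyl group only in 10, which is made under non-basic conditions and used at once.

**8 from 7.** The C3–H and C4–H bonds are cut. Asymmetric hydrogenation of the chromene acid 7 creates C3. The carboxyl group binds the catalyst, the ring fixes the alkene geometry, and the product is a crystalline acid whose enantiomeric purity can be raised if needed.

**7 from 4 and 5.** Ring C is opened at O1–C2 and C3–C4. Salicylaldehyde 4 and acrolein 5 combine by oxa-Michael addition and aldol condensation to enal 6, which is oxidised to 7.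

**4 from 1.** The benzyl group is removed from the para oxygen of 3, and the formyl group of 3 is removed to reach 2-methoxyresorcinol 1. Diol 1 is symmetric, so formylation has only one possible outcome, by way of iminium salt 2.

## Alternatives that were turned down

Alternative 1: The bonds C3–C1' and C4–C4a are cut, and C3–C4 is supplied by 4,4,5,5-tetramethyl-2-vinyl-1,3,2-dioxaborolane A2. In the forward step (3-benzyloxy-2,4,5-trimethoxyphenyl)lithium A3 adds to the boron of A2. Pd(OAc)2 with a chiral ferrocenyl bisphosphine provides a zerovalent palladium species that inserts into the C–O bond of 4-(benzyloxy)-3-methoxy-2-(methoxymethoxy)phenyl trifluoromethanesulfonate A4. The arylpalladium cation derived from A4 binds the vinyl group and triggers 1,2-migration of the aryl group of A3 from boron to carbon, and reductive elimination joins C4 to ring A, giving boronic ester A1 with C3 set.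

- For: three components, two C–C bonds and the stereocentre in one catalytic step, with aryl migrating groups and aryl triflates as the usual partners.
- Against: A1 has no C2. A one-carbon boronate homologation at a hindered secondary benzylic centre, oxidation, removal of the methoxymethyl group and an ether ring closure must follow before the benzyl groups are removed. Both aryl partners, A3 and A4, are ortho-substituted and electron-rich, which slows oxidative addition and invites direct aryl–aryl coupling in place of the migration. The arene behind A3 must also be bought or made with its C3' oxygen already differentiated, which is a multistep problem of its own.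
- Comparison: Alternative 1 is at least as strong in convergence and in catalytic stereocontrol of a C–C bond formation. The chosen route instead assembles the ring B oxygen pattern from a four-carbon building block, sets C3 early on a crystallisable acid, and needs no steps to add a missing ring atom.

Alternative 2: Ring C is cut at C3–C4 and O1–C2. In the forward step base expels sulfinate from 3-(benzyloxy)-2-methoxy-6-{[(4-methylphenyl)sulfonyl]methyl}phenol A6 to release the ortho-quinone methide A8. A chiral diarylprolinol silyl ether catalyst converts (3-benzyloxy-2,4,5-trimethoxyphenyl)acetaldehyde A7 into an enamine, which attacks the methylene of A8 (C3–C4). The phenoxide then closes on the aldehyde carbon (O1–C2) to give lactol A5.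

- For: a known organocatalytic reaction class; ring C and the stereocentre form together, and only deoxygenation at C2 and hydrogenolysis remain.
- Against: C3 of A5 is α to a masked aldehyde and benzylic to an electron-rich ring. Ring–chain tautomerism exposes an enolisable α-aryl aldehyde that the amine catalyst can re-engage, so the configuration can erode. Ionic removal of the C2 hydroxyl passes through an oxocarbenium ion next to C3, from which loss of the C3 proton destroys the stereocentre. A8 has an unsubstituted methylene, is short-lived and tends to oligomerise as soon as it leaves A6, and A7 self-condenses. A7 again requires the differentiated ring B.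
- Comparison: Alternative 2 is shorter once the fragments exist. The chosen route keeps C3 α to a carbonyl group only once, briefly and without base, and never next to a cation.

Alternative 3: The bonds C4–C4a and C8a–O1 are cut. In the forward step zerovalent palladium inserts into the aryl–iodine bond of 1-(benzyloxy)-3-iodo-2-methoxybenzene A10. A chiral norbornene-type mediator relays palladium to the free ortho position of A10, and the palladacycle opens 3-(3-benzyloxy-2,4,5-trimethoxyphenyl)oxetane A11 at one of its two enantiotopic methylenes (C4–C4a). After extrusion of the mediator the alkoxide closes on the ipso carbon (C8a–O1) to give chroman A9, one hydrogenolysis away from 21.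

- For: the shortest plan; the methoxy group of A10 that becomes the C8 methoxy is the ortho substituent this catalysis requires, and the stereocentre comes from desymmetrisation.
- Against: oxetanes are much weaker alkylating partners for such palladacycles than three-membered rings. The methylene to be attacked is neopentyl-like and next to an ortho-substituted aryl group. The chiral mediator is far from the carbon that becomes C3, so there is no secure basis for distinguishing the two methylenes. The step would have to be developed, and A11 again needs the differentiated ring B plus an oxetane synthesis.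
- Comparison: Alternative 3 is clearly stronger in step economy and convergence. The chosen route uses only established reaction types, sets C3 by a well-understood carboxylate-directed hydrogenation, and confines its main risk to one ring expansion of a well-known kind. Its price is a regioisomer separation at step 11.

Key step: step 12

Remark: the facial sense of step 5 is assigned by analogy with acyclic (E)-2-alkyl-3-arylacrylic acids; if the first run shows the opposite sense, Ru(OAc)2[(R)-BINAP] is used and nothing else changes.

## Route

Step 1
Reactants: 1 2-methoxyresorcinol (2-methoxybenzene-1,3-diol)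
Product: 3 2,4-dihydroxy-3-methoxybenzaldehyde, via aryl iminium chloride 2 (not isolated)
Conditions: POCl3, DMF, MeCN, 0 °C to rt; then H2O, 50 °C
Reagents that add atoms: N,N-dimethylformamide, CN(C)C=O; water, O
Why: Vilsmeier–Haack formylation: the two activated positions of 1 (each ortho to one hydroxyl and para to the other) are equivalent by symmetry, so only one aldehyde can form. Iminium salt 2 is too electron-poor for a second attack and is hydrolysed on warming with water.

Step 2
Reactants: 3 2,4-dihydroxy-3-methoxybenzaldehyde
Product: 4 4-(benzyloxy)-2-hydroxy-3-methoxybenzaldehyde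
Conditions: BnBr (1.05 equiv), NaHCO3, KI (cat.), MeCN, 80 °C
Reagents that add atoms: benzyl bromide, BrCc1ccccc1
Why: Williamson ether synthesis under a weak base: the 4-hydroxyl, para to the formyl group, is the more acidic and is unencumbered, whereas the 2-hydroxyl is held in a hydrogen bond to the aldehyde and flanked on both sides. Mono-benzylation at O4 is therefore expected.

Step 3
Reactants: 4 4-(benzyloxy)-2-hydroxy-3-methoxybenzaldehyde; 5 acrolein
Product: 6 7-(benzyloxy)-8-methoxy-2H-chromene-3-carbaldehyde
Conditions: K2CO3 (cat.), 1,4-dioxane, reflux
Reagents that add atoms: none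
Why: Domino oxa-Michael addition/intramolecular aldol condensation: the phenoxide adds to the terminal carbon of acrolein (O1–C2), the enolate closes on the aryl aldehyde (C3–C4) and dehydration gives the conjugated enal. The reaction is routine for salicylaldehydes, including those with an ortho methoxy group.

Step 4
Reactants: 6 7-(benzyloxy)-8-methoxy-2H-chromene-3-carbaldehyde
Product: 7 7-(benzyloxy)-8-methoxy-2H-chromene-3-carboxylic acid
Conditions: NaClO2, NaH2PO4, 2-methyl-2-butene, t-BuOH/H2O, rt
Reagents that add atoms: sodium chlorite, [Na+].[O-]Cl=O
Why: Pinnick oxidation: chlorous acid converts the enal into the acid without touching the C3=C4 bond, and 2-methyl-2-butene removes hypochlorous acid before it can chlorinate ring A.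

Step 5
Reactants: 7 7-(benzyloxy)-8-methoxy-2H-chromene-3-carboxylic acid
Product: 8 (3R)-7-(benzyloxy)-8-methoxychroman-3-carboxylic acid
Conditions: H2 (30 atm), Ru(OAc)2[(S)-BINAP] (1 mol %), MeOH, 30 °C
Reagents that add atoms: none
Why: Asymmetric hydrogenation of an α,β-unsaturated carboxylic acid with a divalent ruthenium BINAP dicarboxylate: the substrate binds as its carboxylate and hydrogen is delivered to one face of the C3=C4 bond, which creates C3. (S)-BINAP is chosen by analogy with acyclic (E)-2-alkyl-3-arylacrylic acids of the same alkene geometry, where it leads to the face that corresponds here to the (3R) acid. The benzyl ether is inert to this homogeneous catalyst.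

Step 6
Reactants: 8 (3R)-7-(benzyloxy)-8-methoxychroman-3-carboxylic acid
Product: 9 [(3S)-7-(benzyloxy)-8-methoxychroman-3-yl]methanol
Conditions: BH3·SMe2, THF, 0 °C to rt; then MeOH
Reagents that add atoms: none
Why: Borane reduction of a carboxylic acid through its acyloxyborane, chemoselective and free of base, so C3 cannot epimerise. The descriptor changes from R to S only because CH2OH ranks below C2.

Step 7
Reactants: 9 [(3S)-7-(benzyloxy)-8-methoxychroman-3-yl]methanol
Product: 10 (3R)-7-(benzyloxy)-8-methoxychroman-3-carbaldehyde
Conditions: Dess–Martin periodinane, NaHCO3, CH2Cl2, 0 °C to rt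
Reagents that add atoms: none
Why: Dess–Martin oxidation under buffered conditions stops at the aldehyde and is a standard way to prepare α-branched aldehydes without epimerisation. Aldehyde 10 is used at once without chromatography, since C3 is now α to a carbonyl group and β to the ring oxygen.

Step 8
Reactants: 10 (3R)-7-(benzyloxy)-8-methoxychroman-3-carbaldehyde
Product: 11 (3S)-7-(benzyloxy)-3-ethynyl-8-methoxychroman
Conditions: dimethyl (1-diazo-2-oxopropyl)phosphonate, K2CO3, MeOH, 0 °C to rt
Reagents that add atoms: dimethyl (1-diazo-2-oxopropyl)phosphonate, COP(=O)(OC)C(=[N+]=[N-])C(C)=O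
Why: Ohira–Bestmann variant of the Seyferth–Gilbert homologation: methanolysis of the reagent releases the diazomethylphosphonate anion, which olefinates the aldehyde, and loss of N2 with a 1,2-hydrogen shift gives the terminal alkyne. Homologation of α-branched aldehydes at 0 °C is normally faster than their enolisation, and once the alkyne is formed C3 is no longer next to a carbonyl group.

Step 9
Reactants: 12 diisopropyl squarate (3,4-diisopropoxycyclobut-3-ene-1,2-dione)
Product: 13 3-hydroxy-4-isopropoxycyclobut-3-ene-1,2-dione
Conditions: NaOH (1.0 equiv), THF/H2O, 0 °C to rt; then 1 M HCl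
Reagents that add atoms: sodium hydroxide, [Na+].[OH-]
Why: Hydrolysis of a vinylogous ester by addition–elimination: hydroxide attacks an alkoxy-bearing ring carbon and expels isopropoxide. The squarate mono-anion so formed is electron-rich and resists a second attack, so one equivalent of base stops at the monoester.

Step 10
Reactants: 13 3-hydroxy-4-isopropoxycyclobut-3-ene-1,2-dione
Product: 14 3-isopropoxy-4-methoxycyclobut-3-ene-1,2-dione
Conditions: MeI, Ag2O, MeCN, rt, dark
Reagents that add atoms: iodomethane, CI
Why: O-Alkylation of the silver salt of a squaric monoester with an alkyl iodide, the classical preparation of squaric esters. No alcohol is present, so the isopropyl group cannot be exchanged and only the mixed diester is expected.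

Step 11
Reactants: 11 (3S)-7-(benzyloxy)-3-ethynyl-8-methoxychroman; 14 3-isopropoxy-4-methoxycyclobut-3-ene-1,2-dione
Product: 16 4-{[(3S)-7-(benzyloxy)-8-methoxychroman-3-yl]ethynyl}-4-hydroxy-2-isopropoxy-3-methoxycyclobut-2-en-1-one (both carbinol epimers), via lithium acetylide 15 (not isolated)
Conditions: n-BuLi (1.0 equiv), THF, −78 °C; cannulated into 14 (1.3 equiv), THF, −78 °C; aq NH4Cl at −78 °C; SiO2
Reagents that add atoms: none
Why: 1,2-Addition of a lithium acetylide to a squarate carbonyl, the standard entry to 4-alkynyl-4-hydroxycyclobutenones; the lithium alkoxide is stable at −78 °C, so a second addition does not occur, and only the acetylenic hydrogen of 11 is acidic enough to be removed. Attack at the carbonyl next to the methoxy-bearing carbon gives 16; the other carbonyl differs only in the size of its neighbouring alkoxy group, so the regioisomer is expected as well and is removed by chromatography. The carbinol centre forms without control, which does not matter because it is destroyed in step 12.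

Step 12
Reactants: 16 4-{[(3S)-7-(benzyloxy)-8-methoxychroman-3-yl]ethynyl}-4-hydroxy-2-isopropoxy-3-methoxycyclobut-2-en-1-one
Product: 18 2-[(3S)-7-(benzyloxy)-8-methoxychroman-3-yl]-6-isopropoxy-5-methoxy-1,4-benzoquinone, via enynyl ketene 17 (not isolated)
Conditions: p-xylene (0.02 M, degassed), reflux (138 °C), Ar
Reagents that add atoms: none
Why: Moore rearrangement, the known thermal conversion of squarate-derived 4-alkynyl-4-hydroxycyclobutenones into 2,3-dialkoxy-1,4-benzoquinones. Heat opens the four-membered ring by conrotatory 4π electrocyclic cleavage of the bond between the carbonyl and the carbinol carbon; the hydroxyl group, as the donor, rotates outward, so the alkyne ends up cis to the ketene in 17. The ketene carbon (the later C2') then bonds to the distal alkyne carbon (C1') in a 6-endo-dig closure that forms ring B as a diradical, with one electron in a σ orbital on C6' and one in the phenoxyl-type π system. Transfer of the hydroxyl hydrogen to C6' collapses the diradical to quinone 18. The selectivity needed is six- over five-membered (5-exo-dig) closure: the five-membered path is favoured only when the alkyne substituent stabilises an exocyclic vinyl radical (aryl, silyl, alkoxy), which the secondary alkyl group at C3 of the chroman does not do. The oxygen pattern is fixed by 16 and not by this step: methoxy arrives at C4', isopropoxy at C3' and the two carbonyls at C2' and C5'. No stereocentre is created, the carbinol centre disappears, and C3 is untouched because the medium is neutral and transfer of its hydrogen to C6' would need a four-membered transition state. High dilution and exclusion of oxygen keep the diradical from intermolecular hydrogen abstraction.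

Step 13
Reactants: 18 2-[(3S)-7-(benzyloxy)-8-methoxychroman-3-yl]-6-isopropoxy-5-methoxy-1,4-benzoquinone
Product: 20 (3S)-7-(benzyloxy)-3-(3-isopropoxy-2,4,5-trimethoxyphenyl)-8-methoxychroman, via hydroquinone 19 (not isolated)
Conditions: Na2S2O4, THF/H2O, rt, Ar; then KOH, Me2SO4, Bu4NBr (cat.), rt
Reagents that add atoms: dimethyl sulfate, COS(=O)(=O)OC
Why: Reductive methylation of a quinone: Na2S2O4 reduces 18 to hydroquinone 19 and both phenoxides are methylated in the same flask before air can reoxidise them. Base is added only after the reduction is complete, so the quinone, whose hydrogen at C3 of the chroman is vinylogously acidic, never meets hydroxide; benzyl and isopropyl ethers are inert.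

Step 14
Reactants: 20 (3S)-7-(benzyloxy)-3-(3-isopropoxy-2,4,5-trimethoxyphenyl)-8-methoxychroman
Product: 21 (3S)-3-(3-hydroxy-2,4,5-trimethoxyphenyl)-8-methoxychroman-7-ol
Conditions: BCl3, C6HMe5, CH2Cl2, −78 to 0 °C; then H2O
Reagents that add atoms: none
Why: Lewis-acid ether cleavage: BCl3 removes the benzyl group at low temperature, the benzyl cation being trapped by pentamethylbenzene, and the secondary isopropyl group on warming, as 2-chloropropane. Both cleavages go through stabilised cations and are much faster than the cleavage of aryl methyl ethers, which are spared if the mixture is kept at or below 0 °C and quenched as soon as the isopropyl group is gone.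

## Compound list

1 | 2-methoxyresorcinol (2-methoxybenzene-1,3-diol) | COc1c(O)cccc1O | starting material
2 | N-(2,4-dihydroxy-3-methoxybenzylidene)-N-methylmethanaminium chloride | C[N+](C)=Cc1ccc(O)c(OC)c1O.[Cl-] | intermediate
3 | 2,4-dihydroxy-3-methoxybenzaldehyde | O=Cc1ccc(O)c(OC)c1O | intermediate
4 | 4-(benzyloxy)-2-hydroxy-3-methoxybenzaldehyde | O=Cc1ccc(OCc2ccccc2)c(OC)c1O | intermediate
5 | acrolein (prop-2-enal) | C=CC=O | starting material
6 | 7-(benzyloxy)-8-methoxy-2H-chromene-3-carbaldehyde | O=CC1=Cc2ccc(OCc3ccccc3)c(OC)c2OC1 | intermediate
7 | 7-(benzyloxy)-8-methoxy-2H-chromene-3-carboxylic acid | OC(=O)C1=Cc2ccc(OCc3ccccc3)c(OC)c2OC1 | intermediate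
8 | (3R)-7-(benzyloxy)-8-methoxychroman-3-carboxylic acid | OC(=O)[C@H]1COc2c(ccc(OCc3ccccc3)c2OC)C1 | intermediate
9 | [(3S)-7-(benzyloxy)-8-methoxychroman-3-yl]methanol | OC[C@H]1COc2c(ccc(OCc3ccccc3)c2OC)C1 | intermediate
10 | (3R)-7-(benzyloxy)-8-methoxychroman-3-carbaldehyde | O=C[C@H]1COc2c(ccc(OCc3ccccc3)c2OC)C1 | intermediate
11 | (3S)-7-(benzyloxy)-3-ethynyl-8-methoxychroman | C#C[C@H]1COc2c(ccc(OCc3ccccc3)c2OC)C1 | intermediate
12 | diisopropyl squarate (3,4-diisopropoxycyclobut-3-ene-1,2-dione) | CC(C)OC1=C(OC(C)C)C(=O)C1=O | starting material
13 | 3-hydroxy-4-isopropoxycyclobut-3-ene-1,2-dione | CC(C)OC1=C(O)C(=O)C1=O | intermediate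
14 | 3-isopropoxy-4-methoxycyclobut-3-ene-1,2-dione | COC1=C(OC(C)C)C(=O)C1=O | intermediate
15 | {[(3S)-7-(benzyloxy)-8-methoxychroman-3-yl]ethynyl}lithium | [Li]C#C[C@H]1COc2c(ccc(OCc3ccccc3)c2OC)C1 | intermediate
16 | 4-{[(3S)-7-(benzyloxy)-8-methoxychroman-3-yl]ethynyl}-4-hydroxy-2-isopropoxy-3-methoxycyclobut-2-en-1-one (carbinol epimers) | OC1(C#C[C@H]2COc3c(ccc(OCc4ccccc4)c3OC)C2)C(OC)=C(OC(C)C)C1=O | intermediate
17 | (3Z)-6-[(3S)-7-(benzyloxy)-8-methoxychroman-3-yl]-4-hydroxy-2-isopropoxy-3-methoxyhexa-1,3-dien-5-yn-1-one | O=C=C(OC(C)C)/C(OC)=C(/O)C#C[C@H]1COc2c(ccc(OCc3ccccc3)c2OC)C1 | intermediate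
18 | 2-[(3S)-7-(benzyloxy)-8-methoxychroman-3-yl]-6-isopropoxy-5-methoxy-1,4-benzoquinone | CC(C)OC1=C(OC)C(=O)C=C([C@H]2COc3c(ccc(OCc4ccccc4)c3OC)C2)C1=O | intermediate
19 | 2-[(3S)-7-(benzyloxy)-8-methoxychroman-3-yl]-6-isopropoxy-5-methoxybenzene-1,4-diol | Oc1cc([C@H]2COc3c(ccc(OCc4ccccc4)c3OC)C2)c(O)c(OC(C)C)c1OC | intermediate
20 | (3S)-7-(benzyloxy)-3-(3-isopropoxy-2,4,5-trimethoxyphenyl)-8-methoxychroman | COc1cc([C@H]2COc3c(ccc(OCc4ccccc4)c3OC)C2)c(OC)c(OC(C)C)c1OC | intermediate
21 | (3S)-3-(3-hydroxy-2,4,5-trimethoxyphenyl)-8-methoxychroman-7-ol | COc1cc([C@H]2COc3c(ccc(O)c3OC)C2)c(OC)c(O)c1OC | target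

## Step count and least certain steps

Total: 14 steps. Longest linear sequence: 12 steps (steps 1–8, then 11–14); steps 9 and 10 form the squarate branch that joins at step 11.

**Step 12 (key step).**
- Risk: the ketene may close on the near alkyne carbon to a five-membered ring, may be captured by its own hydroxyl group, or the diradical may abstract hydrogen from the solvent. The diradical carries only an alkyl substituent and has no extra stabilisation, so the internal hydrogen transfer competes with these channels.
- Fallback: a closed-shell ring expansion that sets out from alkyne 11 and returns at hydroquinone 19. Hydrozirconation of 11 with Cp2Zr(H)Cl and iodination with I2 would give (3S)-7-(benzyloxy)-3-[(E)-2-iodoethenyl]-8-methoxychroman F1. Iodine–lithium exchange on F1 with t-BuLi at −78 °C would give {(E)-2-[(3S)-7-(benzyloxy)-8-methoxychroman-3-yl]ethenyl}lithium F2. Addition of F2 to 14, with the same separation as in step 11, would give 4-{(E)-2-[(3S)-7-(benzyloxy)-8-methoxychroman-3-yl]ethenyl}-4-hydroxy-2-isopropoxy-3-methoxycyclobut-2-en-1-one F3. Heating F3 in toluene would open the four-membered ring, and the ketene so formed closes by 6π electrocyclisation without any radical intermediate and enolises to 19. Hydroquinone 19 is then methylated as in the second half of step 13.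

**Step 11.**
- Risk: lack of discrimination between the two carbonyls of 14, together with incomplete chromatographic resolution. Two regioisomers, each as two carbinol epimers, make four closely related diastereomers.
- Fallback: the sorting is moved behind the ring expansion. It sets out from the unseparated product of step 11, that is 16 together with 4-{[(3S)-7-(benzyloxy)-8-methoxychroman-3-yl]ethynyl}-4-hydroxy-3-isopropoxy-2-methoxycyclobut-2-en-1-one F4. The mixture of 16 and F4 is heated as in step 12, which removes the carbinol centre. Only two compounds then remain, 18 and 2-[(3S)-7-(benzyloxy)-8-methoxychroman-3-yl]-5-isopropoxy-6-methoxy-1,4-benzoquinone F5. Quinones 18 and F5 differ in which alkoxy group lies next to the hindered carbonyl, F5 is removed by chromatography, and the route is rejoined at 18.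

**Step 5.**
- Risk: insufficient or reversed facial selectivity. The ring oxygen beside C2 is a second possible binding site for ruthenium, and the cyclic alkene is more hindered than the acyclic models.
- Minor remedy: recrystallisation of acid 8 to raise its enantiomeric purity.
- Fallback: it sets out from enal 6 and returns at alcohol 9. Reduction of 6 with NaBH4 and CeCl3 in MeOH would give [7-(benzyloxy)-8-methoxy-2H-chromen-3-yl]methanol F6. Asymmetric hydrogenation of F6, a trisubstituted allylic alcohol, with [Ir(cod)(tBu-PHOX)]BArF, used as whichever enantiomer delivers the (3S) alcohol, in CH2Cl2 under H2 would give 9 directly. This also saves one step.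

**Step 8.**
- Risk: epimerisation at C3 of aldehyde 10 under K2CO3 in MeOH, by enolisation or by β-elimination and re-addition of the ring phenoxide, before the homologation is complete.
- Fallback: it sets out from 10 and returns at acetylide 15. Corey–Fuchs olefination (CBr4, PPh3, CH2Cl2, 0 °C) would give (3S)-7-(benzyloxy)-3-(2,2-dibromoethenyl)-8-methoxychroman F7 without base. Treating F7 with two equivalents of n-BuLi in THF at −78 °C would give 15 directly, and it is added to 14 as in step 11.

**Step 14.**
- Risk: loss of a flanked methyl ether (at C4', C2' or C8) during the exposure needed to cleave both groups, and Friedel–Crafts benzylation of the electron-rich rings if the scavenger is outcompeted.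
- Fallback: a two-stage deprotection that sets out from 20 and returns at 21. Hydrogenolysis (H2, Pd/C, EtOAc) would remove the benzyl group without forming a cation and give (3S)-3-(3-isopropoxy-2,4,5-trimethoxyphenyl)-8-methoxychroman-7-ol F8. The isopropyl ether of F8 is then cleaved by a short treatment with BCl3 that starts at −78 °C and is stopped as soon as the ether is gone.

## Further compounds

F1 | step 12 | (3S)-7-(benzyloxy)-3-[(E)-2-iodoethenyl]-8-methoxychroman | I/C=C/[C@H]1COc2c(ccc(OCc3ccccc3)c2OC)C1
F2 | step 12 | {(E)-2-[(3S)-7-(benzyloxy)-8-methoxychroman-3-yl]ethenyl}lithium | [Li]/C=C/[C@H]1COc2c(ccc(OCc3ccccc3)c2OC)C1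
F3 | step 12 | 4-{(E)-2-[(3S)-7-(benzyloxy)-8-methoxychroman-3-yl]ethenyl}-4-hydroxy-2-isopropoxy-3-methoxycyclobut-2-en-1-one (carbinol epimers) | OC1(/C=C/[C@H]2COc3c(ccc(OCc4ccccc4)c3OC)C2)C(OC)=C(OC(C)C)C1=O
F4 | step 11 | 4-{[(3S)-7-(benzyloxy)-8-methoxychroman-3-yl]ethynyl}-4-hydroxy-3-isopropoxy-2-methoxycyclobut-2-en-1-one (carbinol epimers) | OC1(C#C[C@H]2COc3c(ccc(OCc4ccccc4)c3OC)C2)C(OC(C)C)=C(OC)C1=O
F5 | step 11 | 2-[(3S)-7-(benzyloxy)-8-methoxychroman-3-yl]-5-isopropoxy-6-methoxy-1,4-benzoquinone | COC1=C(OC(C)C)C(=O)C=C([C@H]2COc3c(ccc(OCc4ccccc4)c3OC)C2)C1=O
F6 | step 5 | [7-(benzyloxy)-8-methoxy-2H-chromen-3-yl]methanol | OCC1=Cc2ccc(OCc3ccccc3)c(OC)c2OC1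
F7 | step 8 | (3S)-7-(benzyloxy)-3-(2,2-dibromoethenyl)-8-methoxychroman | BrC(Br)=C[C@H]1COc2c(ccc(OCc3ccccc3)c2OC)C1
F8 | step 14 | (3S)-3-(3-isopropoxy-2,4,5-trimethoxyphenyl)-8-methoxychroman-7-ol | COc1cc([C@H]2COc3c(ccc(O)c3OC)C2)c(OC)c(OC(C)C)c1OC
A1 | alternative 1 | 2-[(1S)-1-(3-benzyloxy-2,4,5-trimethoxyphenyl)-2-(4-benzyloxy-3-methoxy-2-(methoxymethoxy)phenyl)ethyl]-4,4,5,5-tetramethyl-1,3,2-dioxaborolane | COc1cc([C@H](Cc2ccc(OCc3ccccc3)c(OC)c2OCOC)B2OC(C)(C)C(C)(C)O2)c(OC)c(OCc2ccccc2)c1OC
A2 | alternative 1 | 4,4,5,5-tetramethyl-2-vinyl-1,3,2-dioxaborolane | C=CB1OC(C)(C)C(C)(C)O1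
A3 | alternative 1 | (3-benzyloxy-2,4,5-trimethoxyphenyl)lithium | [Li]c1cc(OC)c(OC)c(OCc2ccccc2)c1OC
A4 | alternative 1 | 4-(benzyloxy)-3-methoxy-2-(methoxymethoxy)phenyl trifluoromethanesulfonate | COCOc1c(OS(=O)(=O)C(F)(F)F)ccc(OCc2ccccc2)c1OC
A5 | alternative 2 | (3S)-7-benzyloxy-3-(3-benzyloxy-2,4,5-trimethoxyphenyl)-8-methoxychroman-2-ol (C2 anomers) | COc1cc([C@H]2C(O)Oc3c(ccc(OCc4ccccc4)c3OC)C2)c(OC)c(OCc2ccccc2)c1OC
A6 | alternative 2 | 3-(benzyloxy)-2-methoxy-6-{[(4-methylphenyl)sulfonyl]methyl}phenol | COc1c(O)c(CS(=O)(=O)c2ccc(C)cc2)ccc1OCc1ccccc1
A7 | alternative 2 | (3-benzyloxy-2,4,5-trimethoxyphenyl)acetaldehyde | O=CCc1cc(OC)c(OC)c(OCc2ccccc2)c1OC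
A8 | alternative 2 | 3-(benzyloxy)-2-methoxy-6-methylidenecyclohexa-2,4-dien-1-one | C=C1C=CC(OCc2ccccc2)=C(OC)C1=O
A9 | alternative 3 | (3S)-7-benzyloxy-3-(3-benzyloxy-2,4,5-trimethoxyphenyl)-8-methoxychroman | COc1cc([C@H]2COc3c(ccc(OCc4ccccc4)c3OC)C2)c(OC)c(OCc2ccccc2)c1OC
A10 | alternative 3 | 1-(benzyloxy)-3-iodo-2-methoxybenzene | COc1c(I)cccc1OCc1ccccc1
A11 | alternative 3 | 3-(3-benzyloxy-2,4,5-trimethoxyphenyl)oxetane | COc1cc(C2COC2)c(OC)c(OCc2ccccc2)c1OC
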